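**Plan**
1. Atom labels. Carbocycle: C1 (bears the methylidene), C2–C4, C5 (CMe2), C6 and C10 (ring fusion, C10 next to C1), C7, C8, C9 (quaternary). Heterocycle: C11 (CH on C9), C12 (acetal CH), C13 (bridgehead CH), C14 (CHOAc), C15 (lactone C=O), C16 (CHCO2Me), C17 (ester C=O).
2. Cuts. First the two O–C12 bonds of the 2,7-dioxabicyclo[3.2.1]octan-3-one, giving C12 aldehyde, C15 acid and C16 OH. These two carbonyls go back to the C12–C15 bond of a cyclopentane-1,2-diol. Then C13–C16, then C9–C11, and last C9–C10 and C7–C8.
3. Enabling feature. The cyclopentane C6–C7–C8–C9–C10 is cis-fused to the seven-membered ring and C10 is alpha to C1. C6–C7–C10 can therefore be stored as a cyclopropane conjugated with a C1 ketone, and C8–C9 (with its methyl and a carboxyl handle) is methyl methacrylate.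
4. Forward order. Seven-membered ring by one-carbon expansion, cyclopropane, cyclopentane by (3+2) union, C1 methylenation, decarboxylative C9 radical addition to a chloro enone (C9–C11), enolate alkylation (C13–C16), temporary gamma-lactone, glycol cleavage, and last the bicyclic lactone acetal.
5. Stereochemistry. C6 comes from a CBS reduction relayed by hydroxyl-directed cyclopropanation, C10 from the tether at C6, and C9 from convex-face attack. C11 comes from the acetonide of the (3aR,6aR)-enone. It is relayed to C13 (anti alkylation), C14 (hydride anti to the acetonide), C16 (convex-face hydroxylation) and C12 (bridge constraint).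

Key step: step 5

Remark 1: Az stands for the (1R,3aR,8aS)-1,4,4-trimethyl-8-methylidenedecahydroazulen-1-yl group, bonded through C9.
Remark 2 (assumption): step 5 may deliver both C9 epimers. Compounds 9–12 are drawn as the epimer with the carboxyl group on the convex face, and either epimer gives the same C9 radical in step 10.
Remark 3 (assumption): enone 13 is bought as the single (3aR,6aR) enantiomer.

Step 1
Reactants: 1 4,4-dimethylcyclohex-2-en-1-one; 2 (trimethylsilyl)diazomethane
Product: 4 4,4-dimethylcyclohept-2-en-1-one, via alpha-silyl ketone 3 (not isolated)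
Conditions: 2 (1.2 equiv), BF3·OEt2, CH2Cl2, −78 to −30 °C; then 1 M HCl, THF, rt
Reagents that add atoms: (trimethylsilyl)diazomethane (2), C[Si](C)(C)C=[N+]=[N-]
Why: Lewis-acid-promoted diazoalkane homologation (Tiffeneau–Demjanov-type 1,2-shift), in which the saturated alpha' carbon migrates in preference to the vinyl carbon as is usual for cyclic enones, the gem-dimethyl group shields the C=C bond from dipolar cycloaddition, and dilute acid removes silicon from 3; no stereocentre is formed.

Step 2
Reactants: 4 4,4-dimethylcyclohept-2-en-1-one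
Product: 5 (1R)-4,4-dimethylcyclohept-2-en-1-ol
Conditions: (S)-Me-CBS [(S)-1-methyl-3,3-diphenyltetrahydro-1H,3H-pyrrolo[1,2-c][1,3,2]oxazaborole] (10 mol %), BH3·SMe2, THF, −30 °C; MeOH quench
Reagents that add atoms: none
Why: Corey–Bakshi–Shibata reduction, in which the alkenyl arm carrying the quaternary carbon acts as the large group so that the (S)-catalyst should give the (R)-carbinol, the only source of absolute configuration for the carbocycle.

Step 3
Reactants: 5 (1R)-4,4-dimethylcyclohept-2-en-1-ol
Product: 6 (1S,2R,7R)-6,6-dimethylbicyclo[5.1.0]octan-2-ol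
Conditions: Et2Zn, CH2I2, CH2Cl2, −10 °C to rt; aq. NH4Cl
Reagents that add atoms: diiodomethane, ICI
Why: Hydroxyl-directed Simmons–Smith cyclopropanation (Furukawa reagent), in which the zinc alkoxide delivers CH2 (C7) to the alkene face syn to oxygen, as is the rule for cyclohept-2-enols, and thereby fixes C6 and C10.

Step 4
Reactants: 6 (1S,2R,7R)-6,6-dimethylbicyclo[5.1.0]octan-2-ol
Product: 7 (1S,7R)-6,6-dimethylbicyclo[5.1.0]octan-2-one
Conditions: Dess–Martin periodinane, CH2Cl2, 0 °C to rt
Reagents that add atoms: none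
Why: Dess–Martin oxidation of the secondary cyclopropyl carbinol under near-neutral conditions removes the relay stereocentre and leaves the cyclopropane and C6/C10 untouched.

Step 5
Reactants: 7 (1S,7R)-6,6-dimethylbicyclo[5.1.0]octan-2-one; 8 methyl methacrylate
Product: 9 methyl (1R,3aR,8aR)-1,4,4-trimethyl-8-oxodecahydroazulene-1-carboxylate
Conditions: SmI2 (20 mol %), samarium metal (20 mol %), 8 (3 equiv, syringe pump), THF, 60 °C, argon
Reagents that add atoms: methyl methacrylate (8), C=C(C)C(=O)OC
Why: Proposed new method: one electron passes from divalent samarium to the C1 carbonyl of 7, the ketyl breaks the cyclopropane bond C10–C7 to leave a primary radical at C7 and a trivalent samarium enolate C1=C10, the C7 radical adds to the CH2 terminus of 8 (bond C7–C8), the ester-stabilised C9 radical then bonds to the enolate carbon C10 (bond C9–C10), and the ketyl of 9 gives its electron back, so SmI2 acts as a catalyst that samarium metal keeps in its active state. The closest known reaction type is the SmI2-catalysed radical-relay (3+2) coupling of alkyl cyclopropyl ketones with alkenes and alkynes; a ring-fused ketone joined to a 1,1-disubstituted acrylate with formation of a quaternary carbon has not been shown. The one new ring, the cyclopentane C6–C7–C8–C9–C10, closes in the 5-exo-trig mode on the enolate C10=C1. C10 is set by the three-atom tether hanging from C6, which can reach C10 only from the face that C7 already occupies and so should give the cis 5–7 fusion, C6 is not touched and keeps the configuration of 7, and C9 is not controlled and need not be because it becomes planar again in step 10. The step needs cleavage of the exocyclic bond C10–C7 instead of the ring bond C10–C6, which the rigid bicycle secures because only C10–C7 is aligned with the ketyl p orbital, and it needs ring closure to outrun reduction of the C9 radical, which the low stationary concentration of divalent samarium, the absence of a proton source and the polarity match of an electrophilic radical with an electron-rich enolate should favour.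

Step 6
Reactants: 9 methyl (1R,3aR,8aR)-1,4,4-trimethyl-8-oxodecahydroazulene-1-carboxylate
Product: 10 methyl (1R,3aR,8aS)-1,4,4-trimethyl-8-methylidenedecahydroazulene-1-carboxylate
Conditions: Zn, CH2Br2, TiCl4, THF/CH2Cl2, 0 °C to rt
Reagents that add atoms: dibromomethane, BrCBr
Why: Lombardo methylenation, a non-basic gem-dimetallic reagent that converts hindered enolisable ketones without epimerising C10 and ignores the tertiary ester.

Step 7
Reactants: 10 methyl (1R,3aR,8aS)-1,4,4-trimethyl-8-methylidenedecahydroazulene-1-carboxylate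
Product: 11 (1R,3aR,8aS)-1,4,4-trimethyl-8-methylidenedecahydroazulene-1-carboxylic acid
Conditions: EtSNa, DMF, 100 °C; then dilute HCl
Reagents that add atoms: none
Why: SN2 dealkylation of a hindered methyl ester, in which the thiolate attacks the open O-methyl carbon instead of the shielded carbonyl, and no epimerisable centre is present.

Step 8
Reactants: 11 (1R,3aR,8aS)-1,4,4-trimethyl-8-methylidenedecahydroazulene-1-carboxylic acid
Product: 12 N-acyloxyphthalimide of acid 11
Conditions: N-hydroxyphthalimide, diisopropylcarbodiimide, 4-(dimethylamino)pyridine (cat.), CH2Cl2, rt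
Reagents that add atoms: N-hydroxyphthalimide, O=C1c2ccccc2C(=O)N1O
Why: Carbodiimide (Steglich-type) esterification gives the redox-active ester without touching any stereocentre.

Step 9
Reactants: 13 (3aR,6aR)-2,2-dimethyl-3a,6a-dihydro-4H-cyclopenta[d][1,3]dioxol-4-one
Product: 14 (3aR,6aR)-5-chloro-2,2-dimethyl-3a,6a-dihydro-4H-cyclopenta[d][1,3]dioxol-4-one
Conditions: PhICl2, pyridine, CH2Cl2, 0 °C to rt
Reagents that add atoms: (dichloroiodo)benzene, ClI(Cl)c1ccccc1
Why: Alpha-halogenation of an enone by chlorine transfer and pyridine-induced loss of HCl runs without acid and spares the acetonide, and the chlorine both raises the radical affinity of the enone and marks C13 for regiospecific enolate formation.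

Step 10
Reactants: 12 N-acyloxyphthalimide of acid 11; 14 chloro enone
Product: 15 chloro ketone (Az on C11 anti to the acetonide)
Conditions: Ru(bpy)3(PF6)2 (1 mol %), diethyl 2,6-dimethyl-1,4-dihydropyridine-3,5-dicarboxylate (Hantzsch ester, 1.5 equiv), i-Pr2NEt·HBF4, CH2Cl2, blue LEDs, rt
Reagents that add atoms: chloro enone (14), CC1(C)O[C@@H]2C=C(Cl)C(=O)[C@@H]2O1
Why: Photoredox decarboxylative Giese addition of a tertiary radical from an N-acyloxyphthalimide to an alpha-chloro cyclopentenone, in which C9 bonds through the convex face of the cis-hydroazulene (syn to H6 and H10, anti to the C10–C1 bond) and C11 forms on the enone face opposite the acetonide, while the configuration of the C13 chloride is erased in step 11.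

Step 11
Reactants: 15 chloro ketone; 16 methyl bromoacetate
Product: 18 keto ester (CH2CO2Me on C13 trans to Az), via lithium enolate 17 (not isolated)
Conditions: Me2CuLi (from CuI and MeLi), Et2O/THF, −78 to −30 °C; then 16, HMPA, −78 to 0 °C
Reagents that add atoms: methyl bromoacetate (16), COC(=O)CBr
Why: Reductive dehalogenation of the alpha-chloro ketone by the cuprate gives the C14=C13 enolate regiospecifically, and its SN2 alkylation takes place anti to the bulky C11 substituent, which sets C13.

Step 12
Reactants: 18 keto ester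
Product: 20 tricyclic gamma-lactone, via hydroxy ester 19 (not isolated)
Conditions: NaBH4, CeCl3·7H2O, MeOH, −78 to −20 °C; then pyridinium p-toluenesulfonate (cat.), toluene, 60 °C
Reagents that add atoms: none
Why: Luche-type carbonyl reduction with hydride attack on the face opposite the acetonide and the C13 side chain places the C14 oxygen cis to that chain, so that acid-catalysed lactonisation to the cis-fused gamma-lactone follows.

Step 13
Reactants: 20 tricyclic gamma-lactone
Product: 21 C16-hydroxy lactone (OH exo)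
Conditions: KN(SiMe3)2, THF, −78 °C; 3-phenyl-2-(phenylsulfonyl)oxaziridine, −78 °C; AcOH quench
Reagents that add atoms: 3-phenyl-2-(phenylsulfonyl)oxaziridine (Davis oxaziridine), O=S(=O)(c1ccccc1)N1OC1c1ccccc1
Why: Davis oxidation of the potassium lactone enolate, in which the oxaziridine approaches the convex face of the cis-fused lactone (the face of H13 and H14) and so places the C16 oxygen exo as the target requires.

Step 14
Reactants: 21 C16-hydroxy lactone
Product: 22 C16-silyloxy lactone
Conditions: t-BuMe2SiOTf, 2,6-lutidine, CH2Cl2, 0 °C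
Reagents that add atoms: tert-butyldimethylsilyl triflate, CC(C)(C)[Si](C)(C)OS(=O)(=O)C(F)(F)F
Why: Silylation with the triflate and a hindered base protects the crowded alpha-hydroxy lactone without epimerising C16.

Step 15
Reactants: 22 C16-silyloxy lactone; 2 (trimethylsilyl)diazomethane
Product: 24 C14-hydroxy methyl ester, via hydroxy acid 23 (not isolated)
Conditions: LiOH, THF/H2O, 0 °C to rt; cold 0.5 M HCl to pH 4, extraction at 0 °C; 2, toluene/MeOH, 0 °C
Reagents that add atoms: lithium hydroxide, [Li+].[OH-]; (trimethylsilyl)diazomethane (2), C[Si](C)(C)C=[N+]=[N-]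
Why: Irreversible saponification opens the lactone, and esterification of the cold hydroxy acid with the diazoalkane in methanol is fast and neutral, so the methyl ester should form before relactonisation; no stereocentre is affected.

Step 16
Reactants: 24 C14-hydroxy methyl ester
Product: 25 C14 acetate
Conditions: Ac2O, 4-(dimethylamino)pyridine (cat.), pyridine, 0 °C, on freshly made 24
Reagents that add atoms: acetic anhydride, CC(=O)OC(C)=O
Why: Nucleophile-catalysed acylation of the C14 hydroxyl, run at once on fresh 24, blocks relactonisation for good.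

Step 17
Reactants: 25 C14 acetate
Product: 26 C12,C15-diol
Conditions: EtSH, Zn(OTf)2, CH2Cl2, 0 °C to rt
Reagents that add atoms: none
Why: Lewis-acid-mediated transthioketalisation removes the isopropylidene group under non-aqueous, nearly neutral conditions that spare the silyl ether, the acetate, the ester and the 1,1-disubstituted alkene.

Step 18
Reactants: 26 C12,C15-diol
Product: 27 C12,C15-dialdehyde
Conditions: NaIO4 on silica gel, CH2Cl2, rt, on crude 26
Reagents that add atoms: none
Why: Periodate (Malaprade) glycol cleavage of the cis-diol breaks C12–C15 and is inert towards the alkene.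

Step 19
Reactants: 27 C12,C15-dialdehyde
Product: 28 C12-aldehyde C15-acid
Conditions: NaClO2 (1.1 equiv), NaH2PO4, 2-methyl-2-butene, t-BuOH/H2O, 0 °C
Reagents that add atoms: sodium chlorite, [Na+].[O-]Cl=O
Why: Pinnick oxidation with about one equivalent of chlorite should pick the electron-poor, unhindered alpha-acetoxy aldehyde C15 over the C12 aldehyde, which is shielded by the adjacent C11–C9 array, and the scavenger protects the alkene from hypochlorous acid.

Step 20
Reactants: 28 C12-aldehyde C15-acid
Product: 30 CNP0215240.1 (target), via lactol acid 29 (not isolated)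
Conditions: HF·pyridine, THF, 0 °C to rt; then pyridinium p-toluenesulfonate (cat.), 4 Å molecular sieves, CH2Cl2, rt
Reagents that add atoms: none
Why: Fluoride frees the C16 hydroxyl, which adds to the C12 aldehyde to give the five-membered lactol faster than it can be acylated, and acid-catalysed dehydrative acylal formation with the C15 acid closes the six-membered lactone, C12 being fixed by the bridge because only the anomer with its OH cis to the C14–C15 arm can lactonise.

**Compound list**
1 | 4,4-dimethylcyclohex-2-en-1-one | CC1(C)CCC(=O)C=C1 | starting material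
2 | (trimethylsilyl)diazomethane | C[Si](C)(C)C=[N+]=[N-] | starting material
3 | 4,4-dimethyl-7-(trimethylsilyl)cyclohept-2-en-1-one (C–Si centre racemic) | O=C1C=CC(C)(C)CCC1[Si](C)(C)C | intermediate
4 | 4,4-dimethylcyclohept-2-en-1-one | O=C1C=CC(C)(C)CCC1 | intermediate
5 | (1R)-4,4-dimethylcyclohept-2-en-1-ol | O[C@H]1C=CC(C)(C)CCC1 | intermediate
6 | (1S,2R,7R)-6,6-dimethylbicyclo[5.1.0]octan-2-ol (OH syn to the cyclopropane CH2) | O[C@@H]1CCCC(C)(C)[C@@H]2C[C@H]12 | intermediate
7 | (1S,7R)-6,6-dimethylbicyclo[5.1.0]octan-2-one | O=C1CCCC(C)(C)[C@@H]2C[C@H]12 | intermediate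
8 | methyl methacrylate | C=C(C)C(=O)OC | starting material
9 | methyl (1R,3aR,8aR)-1,4,4-trimethyl-8-oxodecahydroazulene-1-carboxylate (cis-fused) | O=C1CCCC(C)(C)[C@@H]2CC[C@@](C)(C(=O)OC)[C@H]12 | intermediate
10 | methyl (1R,3aR,8aS)-1,4,4-trimethyl-8-methylidenedecahydroazulene-1-carboxylate | C=C1CCCC(C)(C)[C@@H]2CC[C@@](C)(C(=O)OC)[C@H]12 | intermediate
11 | (1R,3aR,8aS)-1,4,4-trimethyl-8-methylidenedecahydroazulene-1-carboxylic acid | C=C1CCCC(C)(C)[C@@H]2CC[C@@](C)(C(=O)O)[C@H]12 | intermediate
12 | 1,3-dioxoisoindolin-2-yl (1R,3aR,8aS)-1,4,4-trimethyl-8-methylidenedecahydroazulene-1-carboxylate | C=C1CCCC(C)(C)[C@@H]2CC[C@@](C)(C(=O)ON3C(=O)c4ccccc4C3=O)[C@H]12 | intermediate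
13 | (3aR,6aR)-2,2-dimethyl-3a,6a-dihydro-4H-cyclopenta[d][1,3]dioxol-4-one | CC1(C)O[C@@H]2C=CC(=O)[C@@H]2O1 | starting material
14 | (3aR,6aR)-5-chloro-2,2-dimethyl-3a,6a-dihydro-4H-cyclopenta[d][1,3]dioxol-4-one | CC1(C)O[C@@H]2C=C(Cl)C(=O)[C@@H]2O1 | intermediate
15 | 5-chloro-6-Az-2,2-dimethyltetrahydro-4H-cyclopenta[d][1,3]dioxol-4-one; Az on C11 anti to the dioxolane, Cl on C13 trans to Az | C=C1CCCC(C)(C)[C@@H]2CC[C@@](C)([C@@H]3[C@H]4OC(C)(C)O[C@H]4C(=O)[C@H]3Cl)[C@H]12 | intermediate
16 | methyl bromoacetate | COC(=O)CBr | starting material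
17 | lithium C14=C13 enolate of the dechlorinated ketone | C=C1CCCC(C)(C)[C@@H]2CC[C@@](C)([C@@H]3[C@H]4OC(C)(C)O[C@H]4C([O-])=C3)[C@H]12.[Li+] | intermediate
18 | methyl 2-(6-Az-2,2-dimethyl-4-oxotetrahydro-4H-cyclopenta[d][1,3]dioxol-5-yl)acetate; side chain on C13 trans to Az and on the acetonide face | C=C1CCCC(C)(C)[C@@H]2CC[C@@](C)([C@@H]3[C@H]4OC(C)(C)O[C@H]4C(=O)[C@H]3CC(=O)OC)[C@H]12 | intermediate
19 | C14 alcohol of 18; OH cis to the acetonide and to the C13 side chain | C=C1CCCC(C)(C)[C@@H]2CC[C@@](C)([C@@H]3[C@H]4OC(C)(C)O[C@H]4[C@@H](O)[C@H]3CC(=O)OC)[C@H]12 | intermediate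
20 | tricyclic lactone; gamma-lactone (O on C14, C17=O, C16H2, C13) cis-fused to the cyclopentane on the acetonide face, Az on the other face | C=C1CCCC(C)(C)[C@@H]2CC[C@@](C)([C@@H]3[C@H]4OC(C)(C)O[C@H]4[C@H]5OC(=O)C[C@@H]35)[C@H]12 | intermediate
21 | C16-hydroxy derivative of 20; OH exo, on the face of H13 and H14 | C=C1CCCC(C)(C)[C@@H]2CC[C@@](C)([C@@H]3[C@H]4OC(C)(C)O[C@H]4[C@H]5OC(=O)[C@H](O)[C@@H]35)[C@H]12 | intermediate
22 | C16 tert-butyldimethylsilyl ether of 21 | C=C1CCCC(C)(C)[C@@H]2CC[C@@](C)([C@@H]3[C@H]4OC(C)(C)O[C@H]4[C@H]5OC(=O)[C@H](O[Si](C)(C)C(C)(C)C)[C@@H]35)[C@H]12 | intermediate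
23 | ring-opened C14-hydroxy C17-acid of 22 | C=C1CCCC(C)(C)[C@@H]2CC[C@@](C)([C@@H]3[C@H]4OC(C)(C)O[C@H]4[C@@H](O)[C@H]3[C@H](C(=O)O)O[Si](C)(C)C(C)(C)C)[C@H]12 | intermediate
24 | methyl ester of 23 (C14 OH free) | C=C1CCCC(C)(C)[C@@H]2CC[C@@](C)([C@@H]3[C@H]4OC(C)(C)O[C@H]4[C@@H](O)[C@H]3[C@H](C(=O)OC)O[Si](C)(C)C(C)(C)C)[C@H]12 | intermediate
25 | C14 acetate of 24 | C=C1CCCC(C)(C)[C@@H]2CC[C@@](C)([C@@H]3[C@H]4OC(C)(C)O[C@H]4[C@@H](OC(C)=O)[C@H]3[C@H](C(=O)OC)O[Si](C)(C)C(C)(C)C)[C@H]12 | intermediate
26 | C12,C15-diol from 25; C12 OH, C15 OH, C14 OAc and the C13 side chain all cis, Az trans | C=C1CCCC(C)(C)[C@@H]2CC[C@@](C)([C@@H]3[C@@H](O)[C@@H](O)[C@@H](OC(C)=O)[C@H]3[C@H](C(=O)OC)O[Si](C)(C)C(C)(C)C)[C@H]12 | intermediate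
27 | open-chain dialdehyde; C12 CHO on C11, C15 CHO on C14 | C=C1CCCC(C)(C)[C@@H]2CC[C@@](C)([C@H](C=O)[C@@H]([C@H](OC(C)=O)C=O)[C@H](C(=O)OC)O[Si](C)(C)C(C)(C)C)[C@H]12 | intermediate
28 | C12 aldehyde, C15 carboxylic acid (open form of its six-membered hydroxy lactone) | C=C1CCCC(C)(C)[C@@H]2CC[C@@](C)([C@H](C=O)[C@@H]([C@H](OC(C)=O)C(=O)O)[C@H](C(=O)OC)O[Si](C)(C)C(C)(C)C)[C@H]12 | intermediate
29 | tetrahydrofuran lactol (O16–C12) with free C15 acid; reactive anomer drawn | C=C1CCCC(C)(C)[C@@H]2CC[C@@](C)([C@@H]3[C@H](O)O[C@@H](C(=O)OC)[C@@H]3[C@H](OC(C)=O)C(=O)O)[C@H]12 | intermediate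
30 | CNP0215240.1; methyl 4-acetoxy-8-Az-3-oxo-2,7-dioxabicyclo[3.2.1]octane-6-carboxylate | C=C1CCCC(C)(C)[C@@H]2CC[C@@](C)([C@@H]3[C@@H]4OC(=O)[C@@H](OC(C)=O)[C@H]3[C@H](C(=O)OC)O4)[C@H]12 | target

**Count**
Total steps: 20. Longest linear sequence: 19 (steps 1–8 and 10–20; step 9 is the side branch).

**Steps most likely to fail**

Step 5 (labelled step).
- What may go wrong: reduction of the C9 radical to an ester enolate before it closes on C10. The methacrylate may also oligomerise, started by the samarium enolate or by radicals. Active divalent samarium may be lost, or the ring bond C10–C6 may open in part.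
- Fallback: it sets out from 7 and comes back at 9, and it replaces the one-pot relay by three known operations.
- Me3SiI (Me3SiCl, NaI, MeCN, −20 °C, Et3N quench) opens the same exocyclic bond by iodide attack at C7. This gives {[(3R)-3-(iodomethyl)-4,4-dimethylcyclohept-1-en-1-yl]oxy}trimethylsilane F1, whose enol ether marks C10.
- A tin-free Giese addition ((Me3Si)3SiH, azobis(isobutyronitrile), 8, toluene, 80 °C) forms C7–C8. This gives methyl 4-[(1R)-7,7-dimethyl-3-(trimethylsilyloxy)cyclohept-2-en-1-yl]-2-methylbutanoate F2.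
- LiN(i-Pr)2 at −78 °C (ester enolate) and then MeLi at 0 °C (O–Si cleavage) give the regiodefined dilithium bis-enolate F3.
- CuCl2 in THF/DMF closes C9–C10 by intramolecular oxidative enolate coupling, cis for the same tether reason, to give 9.

Step 15.
- What may go wrong: relactonisation of the cis hydroxy acid or hydroxy ester faster than esterification and acetylation, so that material cycles back to the lactone.
- Fallback: it sets out from 22 and comes back at 25, and it carries C17 as an amide that cannot relactonise under acylation conditions.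
- Me2AlNMe2 (AlMe3, Me2NH·HCl, CH2Cl2) opens the lactone to the C14-hydroxy C17-dimethylamide F4.
- Ac2O, Et3N and 4-(dimethylamino)pyridine give the C14-acetoxy dimethylamide F5.
- Me3OBF4 with 2,6-di-tert-butyl-4-methylpyridine in CH2Cl2 gives the O-methyl imidatonium tetrafluoroborate F6.
- Hydrolysis of F6 in a pH 4 buffer/THF mixture delivers methyl ester 25.

Step 19.
- What may go wrong: poor discrimination between the two aldehydes, with over-oxidation at C12 or incomplete oxidation at C15.
- Fallback: it sets out from 26 and comes back at 28, and it differentiates the two carbons before the ring is cut.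
- 2-Iodoxybenzoic acid (1.1 equiv, DMSO, rt) should oxidise the less encumbered C15 carbinol, since the C12 carbinol lies next to C11 with its quaternary neighbour. This gives the C15-keto C12-hydroxy alpha-ketol F7.
- NaIO4 in THF/H2O then cleaves the ketol directly into C15 acid and C12 aldehyde, which is 28.

**Further compounds**
F1 | step 5 | {[(3R)-3-(iodomethyl)-4,4-dimethylcyclohept-1-en-1-yl]oxy}trimethylsilane | C[Si](C)(C)OC1=C[C@@H](CI)C(C)(C)CCC1
F2 | step 5 | methyl 4-[(1R)-7,7-dimethyl-3-(trimethylsilyloxy)cyclohept-2-en-1-yl]-2-methylbutanoate (C9 epimers) | C[Si](C)(C)OC1=C[C@@H](CCC(C)C(=O)OC)C(C)(C)CCC1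
F3 | step 5 | dilithium bis-enolate of the keto ester | [Li+].[Li+].[O-]C1=C[C@@H](CCC(C)=C([O-])OC)C(C)(C)CCC1
F4 | step 15 | C14-hydroxy C17-dimethylamide | C=C1CCCC(C)(C)[C@@H]2CC[C@@](C)([C@@H]3[C@H]4OC(C)(C)O[C@H]4[C@@H](O)[C@H]3[C@H](C(=O)N(C)C)O[Si](C)(C)C(C)(C)C)[C@H]12
F5 | step 15 | C14-acetoxy dimethylamide | C=C1CCCC(C)(C)[C@@H]2CC[C@@](C)([C@@H]3[C@H]4OC(C)(C)O[C@H]4[C@@H](OC(C)=O)[C@H]3[C@H](C(=O)N(C)C)O[Si](C)(C)C(C)(C)C)[C@H]12
F6 | step 15 | O-methyl imidatonium tetrafluoroborate | C=C1CCCC(C)(C)[C@@H]2CC[C@@](C)([C@@H]3[C@H]4OC(C)(C)O[C@H]4[C@@H](OC(C)=O)[C@H]3[C@H](C(OC)=[N+](C)C)O[Si](C)(C)C(C)(C)C)[C@H]12.F[B-](F)(F)F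
F7 | step 19 | C15-keto C12-hydroxy alpha-ketol | C=C1CCCC(C)(C)[C@@H]2CC[C@@](C)([C@@H]3[C@@H](O)C(=O)[C@@H](OC(C)=O)[C@H]3[C@H](C(=O)OC)O[Si](C)(C)C(C)(C)C)[C@H]12
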